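**Retrosynthetic overview**
1. Tetrahydrofuran ring last: C1'–O by 5-exo oxa-Michael addition of the C13 hydroxyl to a C15-linked benzoquinone (from a dimethoxyarene). C13–OH and C14–H come from syn hydroboration of a C13=C14 alkene, and C14–C15 from Negishi coupling of the C14 enol triflate.
2. Lactone ring: the C4 quaternary centre and C19–O–C20 come from reductive methylation of a C3=C4 enoate and lactonisation with the C20 alcohol.
3. Rings B and A together: intramolecular Diels–Alder reaction of a ring C triene aldehyde forms C5–C10 and C1–C2. The strategy rests on C5 and quaternary C10 lying on the bond shared by rings A and B, with C10 carrying the oxidised carbon C20 (the lactone CH2–O), which at the aldehyde level activates a C10=C1 dienophile.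
4. Ring C first: 2-methylcyclohexenone takes the C10/C1/C20 alkenyl unit by copper-catalysed asymmetric conjugate addition and the C7–C5 chain by enolate allylation (C9, C8). The diene is built by dibromo-olefination, Stille vinylation and methoxycarbonylation.
5. Order of ring formation: C (purchased), then B and A in one step, then the lactone ring, then the tetrahydrofuran ring; the cyclohexenedione ring derives from the arene.

Key step: step 10

Numbering used below: ring A = C1–C5, C10; ring B = C5–C10; ring C = C8, C9, C11–C14; C15 = CH2 on C14; C16, C17, C18 = methyls on C13, C8, C4; C19 = carboxyl carbon on C4; C20 = carbon on C10; C1'–C6' = six-membered ring derived from the arene (C1' bears C15, C6' and C3' bear oxygen). α = face of H5 and H9, β = face of C17 and C20.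

Assumption: both enantiomers of the chiral NHC precursor of step 2 are available (from D- or L-leucinol), and the one that delivers the alkenyl group to give the (3R) adduct is chosen in a test reaction.

**Step 1**
Reactants: 1 2-bromoprop-2-en-1-ol
Product: 2 (2-bromoprop-2-en-1-yl)oxy(tert-butyl)dimethylsilane
Conditions: TBSCl, imidazole, CH2Cl2, 0 °C → rt
Reagents that add atoms: tert-butyldimethylsilyl chloride, CC(C)(C)[Si](C)(C)Cl
Why: Silyl ether formation masks the future C20 hydroxyl so that the alkenyl bromide can be metalated.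

**Step 2**
Reactants: 2 (2-bromoprop-2-en-1-yl)oxy(tert-butyl)dimethylsilane; 3 2-methylcyclohex-2-en-1-one; 4 allyl bromide
Product: 8 (2R,3R)-2-allyl-2-methyl-3-[3-(tert-butyldimethylsilyloxy)prop-1-en-2-yl]cyclohexan-1-one, via alkenyllithium 5 (not isolated), via alkenylmagnesium bromide 6 (not isolated), via magnesium enolate 7 (not isolated)
Conditions: t-BuLi (2 equiv), Et2O, −78 °C; MgBr2·OEt2; then 3, Cu(OTf)2 (cat.), chiral 1-mesityl-3-(1-hydroxy-4-methylpentan-2-yl)imidazolinium hexafluorophosphate (NHC precursor, cat.), Et2O, −30 °C; then 4, DMPU, −30 °C → rt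
Reagents that add atoms: none
Why: Copper-catalysed asymmetric conjugate addition of a Grignard reagent to an α-substituted cyclic enone should set C9 under ligand control and give the C8=C14 magnesium enolate regiospecifically, and C-allylation of that enolate anti to the new C9 substituent should set quaternary C8 with C7 trans to C10.

**Step 3**
Reactants: 8 (2R,3R)-2-allyl-2-methyl-3-[3-(tert-butyldimethylsilyloxy)prop-1-en-2-yl]cyclohexan-1-one
Product: 10 (2R,3R)-2-(3-hydroxypropyl)-2-methyl-3-[3-(tert-butyldimethylsilyloxy)prop-1-en-2-yl]cyclohexan-1-one, via alkyldisiamylborane 9 (not isolated)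
Conditions: Sia2BH (from BH3·SMe2 and 2-methylbut-2-ene), THF, 0 °C; then H2O2, aq. NaOH, 0 °C
Reagents that add atoms: hydrogen peroxide, OO
Why: Anti-Markovnikov hydroboration–oxidation with a bulky dialkylborane, which should react with the monosubstituted allyl alkene far faster than with the hindered 1,1-disubstituted alkene or the ketone next to the quaternary carbon.

**Step 4**
Reactants: 10 (2R,3R)-2-(3-hydroxypropyl)-2-methyl-3-[3-(tert-butyldimethylsilyloxy)prop-1-en-2-yl]cyclohexan-1-one
Product: 11 3-{(1R,6R)-1-methyl-2-oxo-6-[3-(tert-butyldimethylsilyloxy)prop-1-en-2-yl]cyclohexyl}propanal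
Conditions: Dess–Martin periodinane, NaHCO3, CH2Cl2, 0 °C → rt
Reagents that add atoms: none
Why: Dess–Martin oxidation of the primary alcohol gives the C5 aldehyde under buffered conditions that leave the silyl ether and the ketone untouched.

**Step 5**
Reactants: 11 3-{(1R,6R)-1-methyl-2-oxo-6-[3-(tert-butyldimethylsilyloxy)prop-1-en-2-yl]cyclohexyl}propanal
Product: 12 (2R,3R)-2-(4,4-dibromobut-3-en-1-yl)-2-methyl-3-[3-(tert-butyldimethylsilyloxy)prop-1-en-2-yl]cyclohexan-1-one
Conditions: CBr4, PPh3, Zn, CH2Cl2, rt (reagent pre-formed); then 11, 0 °C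
Reagents that add atoms: carbon tetrabromide, BrC(Br)(Br)Br
Why: Ramirez dibromo-olefination (first stage of the Corey–Fuchs sequence) is selective for the aldehyde over the hindered ketone and introduces C4 in a form that allows a stereodefined, stepwise build-up of the branched diene (a phosphonocrotonate olefination would react at its γ-carbon and give the linear 2,4-dienoate instead).

**Step 6**
Reactants: 12 (2R,3R)-2-(4,4-dibromobut-3-en-1-yl)-2-methyl-3-[3-(tert-butyldimethylsilyloxy)prop-1-en-2-yl]cyclohexan-1-one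
Product: 13 (2R,3R)-2-[(3Z)-4-bromohexa-3,5-dien-1-yl]-2-methyl-3-[3-(tert-butyldimethylsilyloxy)prop-1-en-2-yl]cyclohexan-1-one
Conditions: Bu3SnCH=CH2, Pd2(dba)3 (cat.), tri(2-furyl)phosphine, toluene, 90 °C
Reagents that add atoms: tributyl(vinyl)stannane, C=C[Sn](CCCC)(CCCC)CCCC
Why: Stille coupling of a 1,1-dibromoalkene takes place selectively at the less hindered bromide trans to the alkyl chain, which should place the vinyl group (C3=C2) trans to C6 and so fix the diene geometry with the tether outside.

**Step 7**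
Reactants: 13 (2R,3R)-2-[(3Z)-4-bromohexa-3,5-dien-1-yl]-2-methyl-3-[3-(tert-butyldimethylsilyloxy)prop-1-en-2-yl]cyclohexan-1-one
Product: 14 methyl (2Z)-2-ethenyl-5-{(1R,6R)-1-methyl-2-oxo-6-[3-(tert-butyldimethylsilyloxy)prop-1-en-2-yl]cyclohexyl}pent-2-enoate
Conditions: CO (1 atm), Pd(OAc)2 (cat.), dppf (cat.), Et3N, MeOH/DMF, 60 °C, BHT, dilute
Reagents that add atoms: carbon monoxide, [C-]#[O+]; methanol, CO
Why: Palladium-catalysed methoxycarbonylation of the alkenyl bromide proceeds with retention of the double-bond geometry, so C19 should end up cis to C6 on the diene.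

**Step 8**
Reactants: 14 methyl (2Z)-2-ethenyl-5-{(1R,6R)-1-methyl-2-oxo-6-[3-(tert-butyldimethylsilyloxy)prop-1-en-2-yl]cyclohexyl}pent-2-enoate
Product: 15 methyl (2Z)-2-ethenyl-5-[(1R,6R)-6-(3-hydroxyprop-1-en-2-yl)-1-methyl-2-oxocyclohexyl]pent-2-enoate
Conditions: HF·pyridine, pyridine, THF, 0 °C → rt
Reagents that add atoms: none
Why: Buffered fluoride cleavage of the primary silyl ether (desilylation) should free the C20 alcohol without touching the dienoate.

**Step 9**
Reactants: 15 methyl (2Z)-2-ethenyl-5-[(1R,6R)-6-(3-hydroxyprop-1-en-2-yl)-1-methyl-2-oxocyclohexyl]pent-2-enoate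
Product: 16 methyl (2Z)-2-ethenyl-5-[(1R,6R)-1-methyl-2-oxo-6-(3-oxoprop-1-en-2-yl)cyclohexyl]pent-2-enoate
Conditions: Dess–Martin periodinane, NaHCO3, CH2Cl2, 0 °C; cold work-up, solution used at once
Reagents that add atoms: none
Why: Dess–Martin oxidation of the allylic alcohol gives the 2-substituted acrolein quickly at low temperature, so the triene aldehyde is formed last and can be carried directly into the cycloaddition.

**Step 10**
Reactants: 16 methyl (2Z)-2-ethenyl-5-[(1R,6R)-1-methyl-2-oxo-6-(3-oxoprop-1-en-2-yl)cyclohexyl]pent-2-enoate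
Product: 17 tricyclic keto aldehyde (methyl C19 ester on the C3=C4 double bond; 10β-formyl C20; C14 ketone; 5α-H; 9α-H; 8β-methyl)
Conditions: Me2AlCl (2.2 equiv), CH2Cl2 (0.005 M), −78 → −20 °C
Reagents that add atoms: none
Why: A concerted, asynchronous [4+2] cycloaddition, the Lewis acid-promoted intramolecular Diels–Alder reaction of a 1,7,9-decatriene with a 2-substituted acrolein dienophile (a known reaction type), in which Me2AlCl on the C20 formyl oxygen lowers the dienophile LUMO and C1–C2 and C5–C10 form in one step. Ring B closes in the fused mode as a six-membered ring through the four-atom tether C6–C9 in a chair-like arrangement, and ring A is the cyclohexene created by the cycloaddition, with the C3=C4 enoate left as its double bond. C5 and C10 are set relative to each other by the endo orientation of the formyl group combined with the diene geometry (C6 outside), which places H5 trans to C20 and gives the trans A/B fusion. Their sense relative to C8 and C9 is set by ring C, on whose chair both arms are equatorial, so that the chair tether leads to 5α-H and 10β-CHO (trans-anti-trans). The step needs endo (trans-fused) over exo (cis-fused) selectivity and cyclisation over diene dimerisation: the Lewis acid should reinforce the endo preference, the axial C8 methyl penalises the cis-fused arrangement that places C1 syn-axial to it, and high dilution at low temperature suppresses the bimolecular pathway.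

**Step 11**
Reactants: 17 tricyclic keto aldehyde
Product: 18 tricyclic diol (C20 as CH2OH; 14β-OH; C3=C4 enoate retained)
Conditions: NaBH4, MeOH/THF, 0 °C
Reagents that add atoms: none
Why: Borohydride reduction of the aldehyde and of the C14 ketone (axial hydride delivery from the α face, 14β-OH expected; this centre is removed again in step 13) should leave the conjugated ester intact and keep both carbonyls out of the dissolving-metal step.

**Step 12**
Reactants: 18 tricyclic diol
Product: 21 hydroxy lactone (19,20-olide; 4α-methyl C18; 14β-OH), via lithium ester enolate 19 (not isolated), via methylated hydroxy ester 20 (not isolated)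
Conditions: Li, NH3(l)/THF, −78 °C; MeI, −78 → −33 °C; then 1 M HCl, THF, rt
Reagents that add atoms: iodomethane, CI
Why: Birch-type reductive alkylation, in which two-electron reduction of the enoate with protonation at C3 gives the C4 ester enolate that should be methylated from the α face, anti to the axial C20 oxymethyl group (C18 α, C19 β), after which the C20 hydroxyl lactonises onto the syn-axial C19 ester.

**Step 13**
Reactants: 21 hydroxy lactone
Product: 22 keto lactone (19,20-olide; C14 ketone)
Conditions: Dess–Martin periodinane, NaHCO3, CH2Cl2, rt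
Reagents that add atoms: none
Why: Dess–Martin oxidation returns the C14 ketone, while the lactone, which has no α-hydrogen, is inert.

**Step 14**
Reactants: 22 keto lactone
Product: 24 13α-methyl keto lactone, via lithium enolate 23 (not isolated)
Conditions: LiN(iPr)2, THF, −78 °C; MeI, −78 → 0 °C
Reagents that add atoms: iodomethane, CI
Why: Enolate alkylation at C13, the only enolisable position of the ketone since C8 is quaternary, introduces C16 (the C13 configuration is erased in the next step).

**Step 15**
Reactants: 24 13α-methyl keto lactone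
Product: 26 enol triflate (C13(CH3)=C14–OTf; 19,20-olide), via potassium enolate 25 (not isolated)
Conditions: KN(SiMe3)2, THF, −78 °C; PhNTf2, −78 °C → rt
Reagents that add atoms: N-phenylbis(trifluoromethanesulfonimide), O=S(=O)(N(c1ccccc1)S(=O)(=O)C(F)(F)F)C(F)(F)F
Why: O-Triflation of the only possible enolate gives the tetrasubstituted C13=C14 enol triflate, the same pattern as the widely used triflate of 2,2,6-trimethylcyclohexanone.

**Step 16**
Reactants: 26 enol triflate; 27 2-(chloromethyl)-1,4-dimethoxybenzene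
Product: 29 14-(2,5-dimethoxybenzyl) C13=C14 alkene (19,20-olide), via benzylzinc chloride 28 (not isolated)
Conditions: 27, Zn, LiCl, THF, rt; then 26, Pd(OAc)2 (cat.), SPhos (cat.), THF, 60 °C
Reagents that add atoms: none
Why: Negishi coupling of the alkenyl triflate with a benzylic zinc reagent (no β-hydrogen on the transferred group) forms C14–C15 and leaves the tetrasubstituted C13=C14 alkene in place.

**Step 17**
Reactants: 29 14-(2,5-dimethoxybenzyl) C13=C14 alkene
Product: 31 tertiary alcohol (13α-OH; 13β-methyl; 14α-H; 14β-(2,5-dimethoxybenzyl); 19,20-olide), via 13α-alkylborane 30 (not isolated)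
Conditions: BH3·SMe2 (2 equiv), THF, 0 °C → rt; then H2O2, aq. NaOH, 0 °C → rt
Reagents that add atoms: hydrogen peroxide, OO
Why: Hydroboration–oxidation of the tetrasubstituted alkene is a syn addition that should occur on the α face, away from the axial C8 methyl, with boron on the less hindered C13, so that oxidation with retention sets 13α-OH and 14α-H together.

**Step 18**
Reactants: 31 tertiary alcohol
Product: 32 hydroxy quinone (as 31, with the arene converted into a 1,4-benzoquinon-2-yl ring)
Conditions: (NH4)2Ce(NO3)6, MeCN/H2O, 0 °C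
Reagents that add atoms: water, O
Why: Oxidative demethylation of the hydroquinone dimethyl ether by tetravalent cerium gives the para-quinone, while the tertiary alcohol and the lactone are not oxidisable under these conditions.

**Step 19**
Reactants: 32 hydroxy quinone
Product: 33 CNP0290557.1 (target)
Conditions: camphorsulfonic acid (cat.), CH2Cl2, rt
Reagents that add atoms: none
Why: Intramolecular oxa-Michael addition (5-exo-trig) of the C13 hydroxyl to C1', the quinone carbon β to the C3' carbonyl, followed by ketonisation at C2' gives the spiro ene-dione, and because the addition is reversible the C1' configuration should settle under thermodynamic control with the flat C6' carbonyl, not the C2' methylene, cis to the C13 methyl on the new ring.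

**Compound list**
1 | 2-bromoprop-2-en-1-ol | OCC(Br)=C | starting material
2 | (2-bromoprop-2-en-1-yl)oxy(tert-butyl)dimethylsilane | C=C(Br)CO[Si](C)(C)C(C)(C)C | intermediate
3 | 2-methylcyclohex-2-en-1-one | CC1=CCCCC1=O | starting material
4 | allyl bromide | C=CCBr | starting material
5 | [3-(tert-butyldimethylsilyloxy)prop-1-en-2-yl]lithium | [Li]C(=C)CO[Si](C)(C)C(C)(C)C | intermediate (not isolated)
6 | [3-(tert-butyldimethylsilyloxy)prop-1-en-2-yl]magnesium bromide | Br[Mg]C(=C)CO[Si](C)(C)C(C)(C)C | intermediate (not isolated)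
7 | bromomagnesium (3R)-2-methyl-3-[3-(tert-butyldimethylsilyloxy)prop-1-en-2-yl]cyclohex-1-en-1-olate | CC1=C(O[Mg]Br)CCC[C@@H]1C(=C)CO[Si](C)(C)C(C)(C)C | intermediate (not isolated)
8 | (2R,3R)-2-allyl-2-methyl-3-[3-(tert-butyldimethylsilyloxy)prop-1-en-2-yl]cyclohexan-1-one | C=CC[C@]1(C)[C@@H](C(=C)CO[Si](C)(C)C(C)(C)C)CCCC1=O | intermediate
9 | trialkylborane from 8 (boron on C5, two 3-methylbutan-2-yl groups, configuration at those groups undefined) | CC(C)C(C)B(CCC[C@]1(C)[C@@H](C(=C)CO[Si](C)(C)C(C)(C)C)CCCC1=O)C(C)C(C)C | intermediate (not isolated)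
10 | (2R,3R)-2-(3-hydroxypropyl)-2-methyl-3-[3-(tert-butyldimethylsilyloxy)prop-1-en-2-yl]cyclohexan-1-one | OCCC[C@]1(C)[C@@H](C(=C)CO[Si](C)(C)C(C)(C)C)CCCC1=O | intermediate
11 | 3-{(1R,6R)-1-methyl-2-oxo-6-[3-(tert-butyldimethylsilyloxy)prop-1-en-2-yl]cyclohexyl}propanal | O=CCC[C@]1(C)[C@@H](C(=C)CO[Si](C)(C)C(C)(C)C)CCCC1=O | intermediate
12 | (2R,3R)-2-(4,4-dibromobut-3-en-1-yl)-2-methyl-3-[3-(tert-butyldimethylsilyloxy)prop-1-en-2-yl]cyclohexan-1-one | BrC(Br)=CCC[C@]1(C)[C@@H](C(=C)CO[Si](C)(C)C(C)(C)C)CCCC1=O | intermediate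
13 | (2R,3R)-2-[(3Z)-4-bromohexa-3,5-dien-1-yl]-2-methyl-3-[3-(tert-butyldimethylsilyloxy)prop-1-en-2-yl]cyclohexan-1-one | C=C/C(Br)=C/CC[C@]1(C)[C@@H](C(=C)CO[Si](C)(C)C(C)(C)C)CCCC1=O | intermediate
14 | methyl (2Z)-2-ethenyl-5-{(1R,6R)-1-methyl-2-oxo-6-[3-(tert-butyldimethylsilyloxy)prop-1-en-2-yl]cyclohexyl}pent-2-enoate | C=C/C(C(=O)OC)=C/CC[C@]1(C)[C@@H](C(=C)CO[Si](C)(C)C(C)(C)C)CCCC1=O | intermediate
15 | methyl (2Z)-2-ethenyl-5-[(1R,6R)-6-(3-hydroxyprop-1-en-2-yl)-1-methyl-2-oxocyclohexyl]pent-2-enoate | C=C/C(C(=O)OC)=C/CC[C@]1(C)[C@@H](C(=C)CO)CCCC1=O | intermediate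
16 | methyl (2Z)-2-ethenyl-5-[(1R,6R)-1-methyl-2-oxo-6-(3-oxoprop-1-en-2-yl)cyclohexyl]pent-2-enoate (ring C triene aldehyde) | C=C/C(C(=O)OC)=C/CC[C@]1(C)[C@@H](C(=C)C=O)CCCC1=O | intermediate
17 | tricyclic keto aldehyde: C3=C4 enoate with CO2Me (C19) on C4, 10β-CHO (C20), C14 ketone, 5α-H, 9α-H, 8β-CH3 | C[C@@]12CC[C@@H]3[C@](C=O)(CCC=C3C(=O)OC)[C@H]1CCCC2=O | intermediate
18 | tricyclic diol: as 17 with C20 as CH2OH and 14β-OH | C[C@@]12CC[C@@H]3[C@](CO)(CCC=C3C(=O)OC)[C@H]1CCC[C@H]2O | intermediate
19 | trilithium species: C4=C19 ester enolate (geometry undefined) with lithium alkoxides at C20 and C14 | C[C@@]12CC[C@@H]3[C@](CO[Li])(CCCC3=C(OC)O[Li])[C@H]1CCC[C@H]2O[Li] | intermediate (not isolated)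
20 | saturated hydroxy ester: 4α-CH3 (C18), 4β-CO2Me (C19), C20–OH, 14β-OH (present as its lithium alkoxides in the flask) | C[C@@]12CC[C@@H]3[C@](CO)(CCC[C@]3(C)C(=O)OC)[C@H]1CCC[C@H]2O | intermediate (not isolated)
21 | hydroxy lactone: 19,20-olide, 4α-CH3, 14β-OH | C[C@@]12CC[C@@H]3[C@]4(CCC[C@]3(C)C(=O)OC4)[C@H]1CCC[C@H]2O | intermediate
22 | keto lactone: 19,20-olide, C14 ketone | C[C@@]12CC[C@@H]3[C@]4(CCC[C@]3(C)C(=O)OC4)[C@H]1CCCC2=O | intermediate
23 | lithium enolate of 22 (C13=C14–OLi) | C[C@@]12CC[C@@H]3[C@]4(CCC[C@]3(C)C(=O)OC4)[C@H]1CCC=C2O[Li] | intermediate (not isolated)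
24 | 13α-methyl keto lactone (C13 epimer also acceptable) | C[C@@]12CC[C@@H]3[C@]4(CCC[C@]3(C)C(=O)OC4)[C@H]1CC[C@H](C)C2=O | intermediate
25 | potassium enolate of 24 (C13(CH3)=C14–OK) | C[C@@]12CC[C@@H]3[C@]4(CCC[C@]3(C)C(=O)OC4)[C@H]1CCC(C)=C2O[K] | intermediate (not isolated)
26 | enol triflate: C13(CH3)=C14–OSO2CF3, 19,20-olide | C[C@@]12CC[C@@H]3[C@]4(CCC[C@]3(C)C(=O)OC4)[C@H]1CCC(C)=C2OS(=O)(=O)C(F)(F)F | intermediate
27 | 2-(chloromethyl)-1,4-dimethoxybenzene (2,5-dimethoxybenzyl chloride) | COc1ccc(OC)c(CCl)c1 | starting material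
28 | (2,5-dimethoxybenzyl)zinc chloride | COc1ccc(OC)c(C[Zn]Cl)c1 | intermediate (not isolated)
29 | 14-(2,5-dimethoxybenzyl) C13=C14 alkene, 19,20-olide | C[C@@]12CC[C@@H]3[C@]4(CCC[C@]3(C)C(=O)OC4)[C@H]1CCC(C)=C2Cc1cc(OC)ccc1OC | intermediate
30 | 13α-boryl (BH2) adduct of 29: 13β-CH3, 14α-H | C[C@@]12CC[C@@H]3[C@]4(CCC[C@]3(C)C(=O)OC4)[C@H]1CC[C@](C)(B)[C@H]2Cc1cc(OC)ccc1OC | intermediate (not isolated)
31 | tertiary alcohol: 13α-OH, 13β-CH3, 14α-H, 14β-(2,5-dimethoxybenzyl), 19,20-olide | C[C@@]12CC[C@@H]3[C@]4(CCC[C@]3(C)C(=O)OC4)[C@H]1CC[C@](C)(O)[C@H]2Cc1cc(OC)ccc1OC | intermediate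
32 | hydroxy quinone: as 31 with 14β-(1,4-benzoquinon-2-ylmethyl) | C[C@@]12CC[C@@H]3[C@]4(CCC[C@]3(C)C(=O)OC4)[C@H]1CC[C@](C)(O)[C@H]2CC1=CC(=O)C=CC1=O | intermediate
33 | CNP0290557.1 | C[C@@]12CC[C@@H]3[C@]4(CCC[C@]3(C)C(=O)OC4)[C@H]1CC[C@]1(C)O[C@]3(CC(=O)C=CC3=O)C[C@@H]21 | target

**Step count**
Total step count: 19. Longest linear sequence: 19 steps (1 → 33); 3, 4 and 27 enter as purchased materials in steps 2 and 16.

**Steps most likely to fail**

Step 10 (intramolecular Diels–Alder reaction). The cycloaddition may lose its endo (trans-fused) preference, or be outrun by bimolecular dimerisation of the electron-poor diene, because the Lewis acid also binds the diene ester and the ketone. The fallback sets out from bromodiene 13 and defers the ester. HF·pyridine frees the allylic alcohol F3, and Dess–Martin oxidation gives the bromo triene aldehyde F4. The Me2AlCl-promoted intramolecular Diels–Alder reaction of this 2-bromodiene, a normal-demand diene with no Lewis-basic ester and little tendency to dimerise, should give the tricyclic alkenyl bromide F5. Palladium-catalysed methoxycarbonylation of the C4 bromide (CO, MeOH, Et3N, Pd(OAc)2, dppf) then comes back to the route at 17.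

Step 2 (asymmetric conjugate addition and allylation). Transfer of the functionalised alkenyl group may proceed with poor enantioselectivity, and the alkenylmetal may be lost by β-elimination of silyloxide on warming. The fallback sets out from 2, 3 and 4 and gives up the asymmetric catalysis. The same conjugate addition–allylation with alkenylmagnesium bromide 6 and an achiral catalyst (CuBr·SMe2, THF, −78 °C) passes through enolate 7 and its enantiomer F1 and gives the racemic trans ketone, that is 8 together with its enantiomer F2. Separation of the enantiomers by preparative chromatography on a chiral stationary phase comes back to the route at 8.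

Step 17 (hydroboration of the tetrasubstituted alkene). The hindered alkene may react so slowly that reduction of the lactone or delivery of boron to C14 competes. The fallback sets out from keto lactone 22 and introduces C16 after the oxygen.
- KN(SiMe3)2 and then PhNTf2 give, through the potassium enolate F6, the trisubstituted enol triflate F7.
- Negishi coupling with 28 gives the C13(H)=C14 alkene F8.
- Hydroboration (BH3·THF, anti-Markovnikov, α face) gives the alkylborane F9 and, after H2O2/NaOH, the 13α-alcohol F10.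
- Dess–Martin oxidation gives the C13 ketone F11, in which the equatorial 14β-benzyl group is the stable epimer.
- Wittig methylenation (Ph3P=CH2) gives the 13-methylene compound F12.
- Mukaiyama hydration (Mn(dpm)3, PhSiH3, O2, i-PrOH) should trap the tertiary C13 radical from the α face, away from the syn-axial C8 methyl, and comes back to the route at 31.

**Further compounds**
F1 | step 2 | enantiomer of magnesium enolate 7, bromomagnesium (3S)-2-methyl-3-[3-(tert-butyldimethylsilyloxy)prop-1-en-2-yl]cyclohex-1-en-1-olate | CC1=C(O[Mg]Br)CCC[C@H]1C(=C)CO[Si](C)(C)C(C)(C)C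
F2 | step 2 | (2S,3S)-2-allyl-2-methyl-3-[3-(tert-butyldimethylsilyloxy)prop-1-en-2-yl]cyclohexan-1-one (enantiomer of 8) | C=CC[C@@]1(C)[C@H](C(=C)CO[Si](C)(C)C(C)(C)C)CCCC1=O
F3 | step 10 | (2R,3R)-2-[(3Z)-4-bromohexa-3,5-dien-1-yl]-3-(3-hydroxyprop-1-en-2-yl)-2-methylcyclohexan-1-one | C=C/C(Br)=C/CC[C@]1(C)[C@@H](C(=C)CO)CCCC1=O
F4 | step 10 | 2-{(1R,2R)-2-[(3Z)-4-bromohexa-3,5-dien-1-yl]-2-methyl-3-oxocyclohexyl}prop-2-enal | C=C/C(Br)=C/CC[C@]1(C)[C@@H](C(=C)C=O)CCCC1=O
F5 | step 10 | tricyclic alkenyl bromide: as 17 with Br in place of CO2Me on C4 | C[C@@]12CC[C@@H]3[C@](C=O)(CCC=C3Br)[C@H]1CCCC2=O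
F6 | step 17 | potassium enolate of 22 (C13=C14–OK) | C[C@@]12CC[C@@H]3[C@]4(CCC[C@]3(C)C(=O)OC4)[C@H]1CCC=C2O[K]
F7 | step 17 | enol triflate: C13(H)=C14–OSO2CF3, 19,20-olide | C[C@@]12CC[C@@H]3[C@]4(CCC[C@]3(C)C(=O)OC4)[C@H]1CCC=C2OS(=O)(=O)C(F)(F)F
F8 | step 17 | 14-(2,5-dimethoxybenzyl) C13(H)=C14 alkene, 19,20-olide | C[C@@]12CC[C@@H]3[C@]4(CCC[C@]3(C)C(=O)OC4)[C@H]1CCC=C2Cc1cc(OC)ccc1OC
F9 | step 17 | 13α-boryl (BH2) adduct of F8, 14α-H | C[C@@]12CC[C@@H]3[C@]4(CCC[C@]3(C)C(=O)OC4)[C@H]1CC[C@H](B)[C@H]2Cc1cc(OC)ccc1OC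
F10 | step 17 | secondary alcohol: 13α-OH, 14α-H, 14β-(2,5-dimethoxybenzyl), 19,20-olide | C[C@@]12CC[C@@H]3[C@]4(CCC[C@]3(C)C(=O)OC4)[C@H]1CC[C@H](O)[C@H]2Cc1cc(OC)ccc1OC
F11 | step 17 | C13 ketone: 14α-H, 14β-(2,5-dimethoxybenzyl), 19,20-olide | C[C@@]12CC[C@@H]3[C@]4(CCC[C@]3(C)C(=O)OC4)[C@H]1CCC(=O)[C@H]2Cc1cc(OC)ccc1OC
F12 | step 17 | 13-methylene compound: 14α-H, 14β-(2,5-dimethoxybenzyl), 19,20-olide | C[C@@]12CC[C@@H]3[C@]4(CCC[C@]3(C)C(=O)OC4)[C@H]1CCC(=C)[C@H]2Cc1cc(OC)ccc1OC
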